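The side chain is cut between C9', the last methylene of the saturated nine-carbon tether on pyrrole C5, and C10', the first sp2 carbon of the (10'Z,13'Z,16'Z) skipped triene. Both carbons are used as electrophiles: a nickel-catalysed reductive cross-electrophile coupling joins 5-(9-bromononyl)-1H-pyrrole-2-carbaldehyde to (1Z,4Z,7Z)-1-bromodeca-1,4,7-triene and should give the target in the last step. This union of two like-polarised carbons needs no preformed organometallic, so the acidic N–H and the C2 formyl group of the pyrrole ring stay unprotected, and all three Z alkenes arrive ready-made. The bromononyl arm is installed by direct C5–H alkylation of pyrrole-2-carbaldehyde.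

Key step: step 4

Remark: the side-chain carbons are numbered C1' (on pyrrole C5) to C19' (terminal methyl). Compounds 1, 2 and 4 are taken as commercially available.

Step 1
Reactants: 1 1H-pyrrole-2-carbaldehyde; 2 1,9-dibromononane (4 equiv)
Product: 3 5-(9-bromononyl)-1H-pyrrole-2-carbaldehyde
Conditions: PdCl2(MeCN)2 (10 mol %), norbornene (2 equiv), KHCO3 (3 equiv), DMA (0.5 M H2O), 90 °C
Reagents that add atoms: none
Why: This is the Catellani-type norbornene-mediated C–H alkylation known for N–H pyrroles with a C2 acceptor, in which divalent palladium binds at nitrogen, norbornene relays it to C5 and the primary bromide is delivered there only, while the weak base KHCO3 disfavours N-alkylation and the excess of 2 keeps the second bromide intact.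

Step 2
Reactants: 4 (3Z,6Z)-nona-3,6-dien-1-ol
Product: 5 (3Z,6Z)-nona-3,6-dienal
Conditions: Dess–Martin periodinane (1.2 equiv), NaHCO3, CH2Cl2, 0 °C; filtered and used crude at once
Reagents that add atoms: none
Why: Dess–Martin oxidation under bicarbonate buffer should convert the homoallylic primary alcohol into the aldehyde without acid or base strong enough to move the C3=C4 alkene into conjugation or to scramble the two Z alkenes.

Step 3
Reactants: 5 (3Z,6Z)-nona-3,6-dienal
Product: 6 (1Z,4Z,7Z)-1-bromodeca-1,4,7-triene
Conditions: BrCH2PPh3Br (1.3 equiv), KOtBu (1.25 equiv), THF, −78 °C; then 5, −78 °C to 0 °C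
Reagents that add atoms: (bromomethyl)triphenylphosphonium bromide, BrC[P+](c1ccccc1)(c1ccccc1)c1ccccc1.[Br-]
Why: Wittig olefination with the non-stabilised bromo ylide at −78 °C passes through the kinetically favoured cis-oxaphosphetane and should give mainly the Z-alkenyl bromide, and the slight deficit of base avoids dehydrobromination to the alkyne and enolisation of 5.

Step 4
Reactants: 3 5-(9-bromononyl)-1H-pyrrole-2-carbaldehyde; 6 (1Z,4Z,7Z)-1-bromodeca-1,4,7-triene (1.5 equiv)
Product: 7 mycalazal 20, 5-[(10Z,13Z,16Z)-nonadeca-10,13,16-trien-1-yl]-1H-pyrrole-2-carbaldehyde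
Conditions: NiBr2(dme) (10 mol %; dme = 1,2-dimethoxyethane), 2,2'-bipyridine (10 mol %), NaI (0.5 equiv), Zn dust (2 equiv), DMA, 25 °C
Reagents that add atoms: none
Why: Zerovalent nickel–bipyridine, regenerated by Zn, inserts into the C(sp2)–Br bond of 6 with retention, while monovalent nickel halide abstracts the halogen of 3 (partly exchanged to iodide by NaI) to give the primary C9' radical; capture of this radical by the alkenylnickel bromide gives a trivalent alkyl(alkenyl)nickel species whose reductive elimination forms the C9'–C10' bond. The closest known reaction type is the nickel-catalysed reductive cross-electrophile coupling of alkenyl bromides with primary alkyl bromides. No ring is closed and no stereocentre is created; the Z geometry of C10'=C11' is that of 6, kept because oxidative addition and reductive elimination at the sp2 carbon are stereoretentive and no free alkenyl radical is involved. The step needs cross- over homo-coupling, which is secured by the different activation modes of the two bromides (two-electron for the sp2 bromide, one-electron for the sp3 bromide) and a moderate excess of 6. Chemoselectivity toward the pyrrole N–H and the C2 formyl group follows from the absence of any preformed basic or hydridic organometallic, since Zn does not add to the vinylogous formamide carbonyl, and room temperature limits nickel hydride migration along the skipped triene.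

Compound list
1 | 1H-pyrrole-2-carbaldehyde | O=Cc1ccc[nH]1 | starting material
2 | 1,9-dibromononane | BrCCCCCCCCCBr | starting material
3 | 5-(9-bromononyl)-1H-pyrrole-2-carbaldehyde | O=Cc1ccc(CCCCCCCCCBr)[nH]1 | intermediate
4 | (3Z,6Z)-nona-3,6-dien-1-ol | CC/C=C\C/C=C\CCO | starting material
5 | (3Z,6Z)-nona-3,6-dienal | CC/C=C\C/C=C\CC=O | intermediate
6 | (1Z,4Z,7Z)-1-bromodeca-1,4,7-triene | CC/C=C\C/C=C\C/C=C\Br | intermediate
7 | mycalazal 20, 5-[(10Z,13Z,16Z)-nonadeca-10,13,16-trien-1-yl]-1H-pyrrole-2-carbaldehyde | CC/C=C\C/C=C\C/C=C\CCCCCCCCCc1ccc(C=O)[nH]1 | target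

Total step count: 4
Longest linear sequence: 3 steps (4 → 5 → 6 → 7)

Steps most likely to fail

Step 4. What may go wrong is erosion of the Z geometry at C10'=C11' by isomerisation at the alkenylnickel stage or by nickel hydride migration along the skipped triene, together with homodimerisation or hydrodehalogenation of either bromide. The fallback forms the same C9'–C10' bond by a B-alkyl Suzuki–Miyaura coupling; it sets out from 6 and returns at 7. Pyrrole is C2-acylated as its magnesium salt (EtMgBr, then non-8-enoyl chloride, Et2O/toluene) to 1-(1H-pyrrol-2-yl)non-8-en-1-one F1. The ketone is reduced to the methylene (NaBH4, i-PrOH, reflux) to give 2-(non-8-en-1-yl)-1H-pyrrole F2. Hydroboration of the terminal alkene with 9-BBN-H in THF gives 9-[9-(1H-pyrrol-2-yl)nonyl]-9-borabicyclo[3.3.1]nonane F3, which is coupled in the same flask with 6 (Pd(dppf)Cl2, AsPh3, Cs2CO3, DMF/THF/H2O, 25 °C) with retention to 2-[(10Z,13Z,16Z)-nonadeca-10,13,16-trien-1-yl]-1H-pyrrole F4. Vilsmeier–Haack formylation at the free α-position (POCl3, DMF, 0 °C; then aq. NaOAc) should then give 7. The aldehyde is introduced last here because 9-BBN-H would reduce it.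

Step 1. What may go wrong is competing N-alkylation of the acidic pyrrole nitrogen and further reaction of the remote bromide, leading to oligomers. The fallback masks the aldehyde and nitrogen together and alkylates a C5 carbanion; it sets out from 1 and returns at 3. Compound 1 is condensed with dimethylamine (40% aq. Me2NH, Me2NH·HCl, 25 °C) to the 6-(dimethylamino)-1-azafulvene dimer, 5,10-bis(dimethylamino)-5H,10H-dipyrrolo[1,2-a:1',2'-d]pyrazine F5. Twofold lithiation next to each ring nitrogen (t-BuLi, THF, −15 °C) gives the 3,8-dilithio dimer F6, which is alkylated with excess 2 to the 3,8-bis(9-bromononyl) dimer F7. Mild hydrolysis (aq. NaHCO3, THF, 60 °C) then releases two equivalents of 3.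

Step 3. What may go wrong is incomplete Z selectivity of the bromo-olefination and base-induced migration of the C3=C4 alkene of 5 into conjugation before the ylide adds. The fallback avoids any base and sets the geometry by a selective reduction; it sets out from 5 and returns at 6. Compound 5 is converted with CBr4/PPh3 (CH2Cl2, 0 °C) into (4Z,7Z)-1,1-dibromodeca-1,4,7-triene F8. The bromine trans to the chain is then removed selectively by hydrogenolysis with Bu3SnH under Pd(PPh3)4 catalysis (toluene, 25 °C), which should leave the Z-alkenyl bromide 6.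

Further compounds
F1 | step 4 | 1-(1H-pyrrol-2-yl)non-8-en-1-one | C=CCCCCCCC(=O)c1ccc[nH]1
F2 | step 4 | 2-(non-8-en-1-yl)-1H-pyrrole | C=CCCCCCCCc1ccc[nH]1
F3 | step 4 | 9-[9-(1H-pyrrol-2-yl)nonyl]-9-borabicyclo[3.3.1]nonane | B1(CCCCCCCCCc2ccc[nH]2)C2CCCC1CCC2
F4 | step 4 | 2-[(10Z,13Z,16Z)-nonadeca-10,13,16-trien-1-yl]-1H-pyrrole | CC/C=C\C/C=C\C/C=C\CCCCCCCCCc1ccc[nH]1
F5 | step 1 | 5,10-bis(dimethylamino)-5H,10H-dipyrrolo[1,2-a:1',2'-d]pyrazine (6-(dimethylamino)-1-azafulvene dimer) | CN(C)C1c2cccn2C(N(C)C)c2cccn21
F6 | step 1 | 3,8-dilithio-5,10-bis(dimethylamino)-5H,10H-dipyrrolo[1,2-a:1',2'-d]pyrazine | CN(C)C1c2ccc([Li])n2C(N(C)C)c2ccc([Li])n21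
F7 | step 1 | 3,8-bis(9-bromononyl)-5,10-bis(dimethylamino)-5H,10H-dipyrrolo[1,2-a:1',2'-d]pyrazine | CN(C)C1c2ccc(CCCCCCCCCBr)n2C(N(C)C)c2ccc(CCCCCCCCCBr)n21
F8 | step 3 | (4Z,7Z)-1,1-dibromodeca-1,4,7-triene | CC/C=C\C/C=C\CC=C(Br)Br
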